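**Retrosynthetic overview**
- Target 13 is traced back to 12 by removal of the two MOM acetals on O3 and O3', and 12 to 10 by methylation of the unchelated O7.
- Key disconnection: the two aryl–CH2 bonds at C6 and C8 of ring A, which leads back to prenyl bromide 7 and the 5,7-dihydroxyflavonol 6.
- The strategy rests on C6 and C8 being the only unsubstituted carbons of the phloroglucinol-type ring A: C6 lies between C5–OH and C7–OH, C8 between C7–OH and C8a–O1.
- Precursor 6 comes from tamarixetin 1 by 7-O-benzylation, MOM protection of O3 and O3', and hydrogenolysis.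
- No ring is formed in the route: rings A, B and C are all taken intact from tamarixetin.

Key step: step 4

Remark: the target has no stereocentre, and tamarixetin (4'-O-methylquercetin) is assumed to be purchasable, so no configuration has to be set.

**Step 1**
Reactants: 1 tamarixetin; 2 benzyl bromide
Product: 3 7-(benzyloxy)-3,5-dihydroxy-2-(3-hydroxy-4-methoxyphenyl)chromen-4-one
Conditions: BnBr (1.05 equiv), K2CO3 (1.1 equiv), DMF, argon, 0 °C to rt
Reagents that add atoms: benzyl bromide, BrCc1ccccc1
Why: Williamson etherification, in which the 7-OH (conjugated through ring A with the C4 carbonyl and not chelated) is the most acidic hydroxyl of 1, so one equivalent of base and bromide should alkylate O7 ahead of O3, O3' and the chelated O5.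

**Step 2**
Reactants: 3 7-(benzyloxy)-3,5-dihydroxy-2-(3-hydroxy-4-methoxyphenyl)chromen-4-one; 4 chloromethyl methyl ether
Product: 5 7-(benzyloxy)-5-hydroxy-3-(methoxymethoxy)-2-[4-methoxy-3-(methoxymethoxy)phenyl]chromen-4-one
Conditions: MOMCl (2.4 equiv), iPr2NEt (3 equiv), CH2Cl2–DMF, 0 °C to rt
Reagents that add atoms: chloromethyl methyl ether, COCCl
Why: MOM acetal formation at the two free hydroxyls O3 and O3' under amine base, while the 5-OH, hydrogen-bonded to the C4 carbonyl, is the least nucleophilic oxygen and should stay free with a controlled amount of MOMCl.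

**Step 3**
Reactants: 5 7-(benzyloxy)-5-hydroxy-3-(methoxymethoxy)-2-[4-methoxy-3-(methoxymethoxy)phenyl]chromen-4-one
Product: 6 5,7-dihydroxy-3-(methoxymethoxy)-2-[4-methoxy-3-(methoxymethoxy)phenyl]chromen-4-one
Conditions: H2 (1 atm), 10% Pd/C, EtOAc–THF, rt
Reagents that add atoms: none
Why: Hydrogenolysis of the benzyl ether over palladium on carbon, under which the MOM acetals, the aryl methyl ether and the conjugated tetrasubstituted C2=C3 bond of the chromone should be inert in a neutral solvent.

**Step 4**
Reactants: 6 5,7-dihydroxy-3-(methoxymethoxy)-2-[4-methoxy-3-(methoxymethoxy)phenyl]chromen-4-one; 7 prenyl bromide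
Product: 10 5,7-dihydroxy-3-(methoxymethoxy)-2-[4-methoxy-3-(methoxymethoxy)phenyl]-6,8-bis(3-methylbut-2-enyl)chromen-4-one, via 6-prenyl monoalkylation product 8 (not isolated), via 8-prenyl monoalkylation product 9 (not isolated)
Conditions: prenyl bromide (2.5 equiv), 10% aq KOH, 0 °C to rt
Reagents that add atoms: prenyl bromide, CC(C)=CCBr
Why: Aqueous KOH ionises the 7-OH (and in part the 5-OH) of 6, and the delocalised phenoxide attacks the primary CH2 of prenyl bromide by SN2 through C6 or C8; the cyclohexadienone formed re-aromatises by tautomerisation to 8 or 9, and a second alkylation at the remaining ring A carbon gives 10. The closest known reaction type is the base-mediated nuclear C-prenylation of 5,7-dihydroxyflavonoids and acylphloroglucinols by prenyl bromide in aqueous alkali, an electrophilic aromatic substitution on a phenoxide that mirrors prenyltransferase chemistry. No ring is closed and no stereocentre is created, so the step only forms the two aryl–CH2 bonds C6–C1'' and C8–C1''. The selectivity needed is C- over O-alkylation, normal (SN2) over reverse (SN2') attachment, and alkylation of ring A only. Water hydrogen-bonds to and shields the phenoxide oxygens, the bromide is attacked at its unhindered primary carbon, C6 and C8 are the only unsubstituted ring A carbons and each sits between two oxygen-bearing carbons, and O3 and O3' are masked as alkali-stable MOM acetals while the chelated 5-OH is a poor O-nucleophile. Mono-prenylated 8 and 9 recovered from the mixture can be resubmitted, and the amount of bromide is limited to suppress geminal dialkylation.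

**Step 5**
Reactants: 10 5,7-dihydroxy-3-(methoxymethoxy)-2-[4-methoxy-3-(methoxymethoxy)phenyl]-6,8-bis(3-methylbut-2-enyl)chromen-4-one; 11 methyl iodide
Product: 12 5-hydroxy-7-methoxy-3-(methoxymethoxy)-2-[4-methoxy-3-(methoxymethoxy)phenyl]-6,8-bis(3-methylbut-2-enyl)chromen-4-one
Conditions: MeI (1.5 equiv), K2CO3 (1.5 equiv), acetone, rt to 40 °C
Reagents that add atoms: methyl iodide, CI
Why: Williamson O-methylation, in which the 7-OH is the more acidic of the two remaining phenols and is not held in the hydrogen bond to C4=O that deactivates the 5-OH, so carbonate base in an aprotic solvent should give the 7-methyl ether by O-alkylation.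

**Step 6**
Reactants: 12 5-hydroxy-7-methoxy-3-(methoxymethoxy)-2-[4-methoxy-3-(methoxymethoxy)phenyl]-6,8-bis(3-methylbut-2-enyl)chromen-4-one
Product: 13 3,5-dihydroxy-2-(3-hydroxy-4-methoxyphenyl)-7-methoxy-6,8-bis(3-methylbut-2-enyl)chromen-4-one (CNP0261856.0)
Conditions: HCl (1.25 M in MeOH), THF, rt
Reagents that add atoms: none
Why: Acid-catalysed solvolysis of the two MOM acetals in methanol, which carries the formaldehyde unit off as its dimethyl acetal, under dilute anhydrous acid at room temperature that should be too mild to protonate the trisubstituted prenyl alkenes.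

**Compound list**
1 | tamarixetin, 3,5,7-trihydroxy-2-(3-hydroxy-4-methoxyphenyl)chromen-4-one | COc1ccc(-c2oc3cc(O)cc(O)c3c(=O)c2O)cc1O | starting material
2 | benzyl bromide | BrCc1ccccc1 | starting material
3 | 7-(benzyloxy)-3,5-dihydroxy-2-(3-hydroxy-4-methoxyphenyl)chromen-4-one | COc1ccc(-c2oc3cc(OCc4ccccc4)cc(O)c3c(=O)c2O)cc1O | intermediate
4 | chloromethyl methyl ether | COCCl | starting material
5 | 7-(benzyloxy)-5-hydroxy-3-(methoxymethoxy)-2-[4-methoxy-3-(methoxymethoxy)phenyl]chromen-4-one | COCOc1cc(-c2oc3cc(OCc4ccccc4)cc(O)c3c(=O)c2OCOC)ccc1OC | intermediate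
6 | 5,7-dihydroxy-3-(methoxymethoxy)-2-[4-methoxy-3-(methoxymethoxy)phenyl]chromen-4-one | COCOc1cc(-c2oc3cc(O)cc(O)c3c(=O)c2OCOC)ccc1OC | intermediate
7 | prenyl bromide, 1-bromo-3-methylbut-2-ene | CC(C)=CCBr | starting material
8 | 5,7-dihydroxy-3-(methoxymethoxy)-2-[4-methoxy-3-(methoxymethoxy)phenyl]-6-(3-methylbut-2-enyl)chromen-4-one | COCOc1cc(-c2oc3cc(O)c(CC=C(C)C)c(O)c3c(=O)c2OCOC)ccc1OC | intermediate
9 | 5,7-dihydroxy-3-(methoxymethoxy)-2-[4-methoxy-3-(methoxymethoxy)phenyl]-8-(3-methylbut-2-enyl)chromen-4-one | COCOc1cc(-c2oc3c(CC=C(C)C)c(O)cc(O)c3c(=O)c2OCOC)ccc1OC | intermediate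
10 | 5,7-dihydroxy-3-(methoxymethoxy)-2-[4-methoxy-3-(methoxymethoxy)phenyl]-6,8-bis(3-methylbut-2-enyl)chromen-4-one | COCOc1cc(-c2oc3c(CC=C(C)C)c(O)c(CC=C(C)C)c(O)c3c(=O)c2OCOC)ccc1OC | intermediate
11 | methyl iodide | CI | starting material
12 | 5-hydroxy-7-methoxy-3-(methoxymethoxy)-2-[4-methoxy-3-(methoxymethoxy)phenyl]-6,8-bis(3-methylbut-2-enyl)chromen-4-one | COCOc1cc(-c2oc3c(CC=C(C)C)c(OC)c(CC=C(C)C)c(O)c3c(=O)c2OCOC)ccc1OC | intermediate
13 | 3,5-dihydroxy-2-(3-hydroxy-4-methoxyphenyl)-7-methoxy-6,8-bis(3-methylbut-2-enyl)chromen-4-one | COc1ccc(-c2oc3c(CC=C(C)C)c(OC)c(CC=C(C)C)c(O)c3c(=O)c2O)cc1O | target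

**Step count**
Total steps: 6. Longest linear sequence: 6 steps (1 → 3 → 5 → 6 → 10 → 12 → 13).

**Steps most likely to fail**

1. Step 4. The phenoxide may alkylate on O7 instead of carbon, may stop after one prenyl group, or may over-alkylate to dearomatised geminal diprenyl dienones. This step is expected to be the lowest-yielding of the route, and its work-up is kept near pH 6 with a phosphate buffer to spare the MOM acetals. The fallback replaces phenoxide alkylation by halogenation and cross-coupling at the same two carbons. Setting out from 6, NIS (2.2 equiv) in DMF at rt should iodinate both free ring A carbons to give 5,7-dihydroxy-6,8-diiodo-3-(methoxymethoxy)-2-[4-methoxy-3-(methoxymethoxy)phenyl]chromen-4-one F1. MeI and K2CO3 in acetone should then methylate the 7-OH, made more acidic by the two flanking iodines, to give 5-hydroxy-6,8-diiodo-7-methoxy-3-(methoxymethoxy)-2-[4-methoxy-3-(methoxymethoxy)phenyl]chromen-4-one F2. A double Stille coupling of F2 with tributyl(3-methylbut-2-enyl)stannane (Pd(PPh3)4, zerovalent palladium, DMF, 90 °C) should attach both prenyl groups through their CH2 carbons. The fallback comes back to the route at 12.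

2. Step 1. Discrimination between O7 and the other hydroxyls may be poor, with over-alkylation at O3 or O3'. The fallback fixes the regiochemistry through esters. Setting out from 1, Ac2O in pyridine should give tamarixetin 3,5,7,3'-tetraacetate F3. PhSH and imidazole in NMP at 0 °C should cleave only the 7-O-acetate, whose phenoxide is the best leaving group, to give 3,5-diacetoxy-2-(3-acetoxy-4-methoxyphenyl)-7-hydroxychromen-4-one F4. BnBr and K2CO3 in acetone at rt should benzylate the single free hydroxyl to give 3,5-diacetoxy-2-(3-acetoxy-4-methoxyphenyl)-7-(benzyloxy)chromen-4-one F5. K2CO3 in MeOH under argon should remove the three acetates, and the fallback comes back to the route at 3.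

3. Step 6. The prenyl alkenes may be protonated during acetal cleavage, leading to ring closure of the C6 side chain onto O5 or to addition of HCl or methanol across the double bonds. The fallback avoids Brønsted acid by exchanging the acetals for silyl ethers. Setting out from 12, TMSOTf with an excess of 2,2'-bipyridyl in MeCN at 0 °C should transfer each methoxymethyl group to the pyridine nitrogen and give 5-hydroxy-7-methoxy-6,8-bis(3-methylbut-2-enyl)-3-(trimethylsilyloxy)-2-[4-methoxy-3-(trimethylsilyloxy)phenyl]chromen-4-one F6. Any silyl group taken up at O5 would be lost in the next operation. Addition of water at neutral pH should hydrolyse the aryl and enol silyl ethers of F6, and the fallback comes back to the route at 13.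

**Further compounds**
F1 | step 4 | 5,7-dihydroxy-6,8-diiodo-3-(methoxymethoxy)-2-[4-methoxy-3-(methoxymethoxy)phenyl]chromen-4-one | COCOc1cc(-c2oc3c(I)c(O)c(I)c(O)c3c(=O)c2OCOC)ccc1OC
F2 | step 4 | 5-hydroxy-6,8-diiodo-7-methoxy-3-(methoxymethoxy)-2-[4-methoxy-3-(methoxymethoxy)phenyl]chromen-4-one | COCOc1cc(-c2oc3c(I)c(OC)c(I)c(O)c3c(=O)c2OCOC)ccc1OC
F3 | step 1 | tamarixetin 3,5,7,3'-tetraacetate, 3,5,7-triacetoxy-2-(3-acetoxy-4-methoxyphenyl)chromen-4-one | COc1ccc(-c2oc3cc(OC(C)=O)cc(OC(C)=O)c3c(=O)c2OC(C)=O)cc1OC(C)=O
F4 | step 1 | 3,5-diacetoxy-2-(3-acetoxy-4-methoxyphenyl)-7-hydroxychromen-4-one | COc1ccc(-c2oc3cc(O)cc(OC(C)=O)c3c(=O)c2OC(C)=O)cc1OC(C)=O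
F5 | step 1 | 3,5-diacetoxy-2-(3-acetoxy-4-methoxyphenyl)-7-(benzyloxy)chromen-4-one | COc1ccc(-c2oc3cc(OCc4ccccc4)cc(OC(C)=O)c3c(=O)c2OC(C)=O)cc1OC(C)=O
F6 | step 6 | 5-hydroxy-7-methoxy-6,8-bis(3-methylbut-2-enyl)-3-(trimethylsilyloxy)-2-[4-methoxy-3-(trimethylsilyloxy)phenyl]chromen-4-one | COc1ccc(-c2oc3c(CC=C(C)C)c(OC)c(CC=C(C)C)c(O)c3c(=O)c2O[Si](C)(C)C)cc1O[Si](C)(C)C
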